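**Retrosynthetic overview**
- The target comes from one-pot methanolysis of an all-cis oxan-4-yl trifluoroacetate that still carries an aryl acetate and a phenolic silyl ether.
- That trifluoroacetate comes from a new ring-opening Prins cyclisation of a cis-2-aryl-4-allyl-1,3-dioxolane. This step makes the C–C bond from the acetal carbon to the alkene terminus, the oxane ring, and the two ring stereocentres next to the aryl group and at the carbinol.
- The dioxolane comes from vanillin acetate and an anti-1,2-diol.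
- The diol comes from CuI-catalysed opening of an erythro epoxy alcohol by an aryl Grignard reagent. The epoxy alcohol comes from a Sharpless kinetic resolution of racemic hexa-1,5-dien-3-ol, which sets both carbinol centres.
- Ring order: epoxide (step 1, used up in step 3), then 1,3-dioxolane (step 4, used up in step 5), then the oxane (step 5). Both benzene rings are bought.

Assumption: the SMILES is read as the all-cis oxane (2R,4R,6S, with the guaiacyl-bearing carbon as C2) with a (1R) side-chain carbinol anti to the ring oxygen; racemic hexa-1,5-dien-3-ol, (4-bromophenoxy)(tert-butyl)dimethylsilane and vanillin acetate are taken as purchasable.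

**Step 1**
Reactants: 1 (±)-hexa-1,5-dien-3-ol (racemic)
Product: 2 (1S)-1-[(2R)-oxiran-2-yl]but-3-en-1-ol (erythro; equivalently (2R,3S)-1,2-epoxyhex-5-en-3-ol)
Conditions: Ti(OiPr)4 (15 mol %), L-(+)-diisopropyl tartrate (18 mol %), t-BuOOH (0.45 equiv), 4 Å MS, CH2Cl2, −20 °C, 4 d
Reagents that add atoms: tert-butyl hydroperoxide, CC(C)(C)OO
Why: Sharpless asymmetric epoxidation run as a kinetic resolution: the Ti/L-(+)-tartrate catalyst epoxidises the allylic vinyl group of (S)-1 much faster than that of (R)-1 (the homoallylic alkene is untouched) and does so erythro-selectively, so the carbinol centre (S) is selected and the epoxide centre (R) is created in one step, and stopping near 45 % conversion keeps the ee of 2 high.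

**Step 2**
Reactants: 3 (4-bromophenoxy)(tert-butyl)dimethylsilane
Product: 4 {4-[(tert-butyldimethylsilyl)oxy]phenyl}magnesium bromide (titrated THF solution)
Conditions: Mg turnings (1.2 equiv), I2 (cat.), THF, 40–60 °C, 2 h
Reagents that add atoms: magnesium, [Mg]
Why: Grignard formation by insertion of Mg into the aryl C–Br bond; the phenolic silyl ether tolerates it and no stereocentre is involved.

**Step 3**
Reactants: 2 (1S)-1-[(2R)-oxiran-2-yl]but-3-en-1-ol; 4 {4-[(tert-butyldimethylsilyl)oxy]phenyl}magnesium bromide (3.0 equiv)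
Product: 5 (2R,3S)-1-{4-[(tert-butyldimethylsilyl)oxy]phenyl}hex-5-ene-2,3-diol (anti diol)
Conditions: CuI (10 mol %), THF, −30 → 0 °C; aq. NH4Cl
Reagents that add atoms: none
Why: Copper-catalysed SN2 opening of a terminal epoxide by an aryl Grignard reagent at the unhindered CH2 (the first equivalent of 4 only deprotonates the hydroxyl); no bond to either stereocentre is broken, so the erythro (2R,3S) pattern of 2 is carried into the anti diol.

**Step 4**
Reactants: 5 (2R,3S)-1-{4-[(tert-butyldimethylsilyl)oxy]phenyl}hex-5-ene-2,3-diol; 6 4-formyl-2-methoxyphenyl acetate (vanillin acetate, 1.05 equiv)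
Product: 7 4-[(4S,5R)-4-allyl-5-{4-[(tert-butyldimethylsilyl)oxy]benzyl}-1,3-dioxolan-2-yl]-2-methoxyphenyl acetate (cis-4,5 ring; C4 is the allyl-bearing carbon; about 1:1 mixture of epimers at the acetal carbon)
Conditions: PPTS (10 mol %), PhMe, Dean–Stark, reflux, 3 h
Reagents that add atoms: none
Why: Acid-catalysed acetalisation of an aromatic aldehyde with a 1,2-diol, driven by azeotropic removal of water; both carbinol centres keep their configuration (hence the cis ring) and the new acetal centre need not be controlled because it becomes sp2 in step 5.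

**Step 5**
Reactants: 7 4-[(4S,5R)-4-allyl-5-{4-[(tert-butyldimethylsilyl)oxy]benzyl}-1,3-dioxolan-2-yl]-2-methoxyphenyl acetate
Product: 10 (2R,4R,6S)-2-(4-hydroxy-3-methoxyphenyl)-6-[(1R)-1-hydroxy-2-(4-hydroxyphenyl)ethyl]oxan-4-ol (target CNP0116327.2), via oxocarbenium trifluoroacetate 8 (not isolated), via all-cis oxan-4-yl trifluoroacetate 9 (not isolated)
Conditions: CF3CO2H (15 equiv), CH2Cl2 (0.05 M), −10 → 23 °C, 3 h; evaporate (PhMe azeotrope); then K2CO3 (3 equiv), MeOH, 23 °C, 8 h, Ar
Reagents that add atoms: trifluoroacetic acid, OC(=O)C(F)(F)F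
Why: Proposed new method: ring-opening Prins cyclisation of a cis-4-allyl-2-aryl-1,3-dioxolane made from an unprotected 1,2-diol – CF3CO2H protonates either acetal oxygen and opens the strained cis-dioxolane reversibly (5-exo re-closure is fast), but only the oxocarbenium ion that keeps the oxygen on the allyl-bearing carbon (8) is homoallylic and can close through a six-membered chair, whereas its regioisomer could only form an oxepane or attack the silyloxyarene at a position meta to oxygen, so the equilibrating mixture drains through 8 (Curtin–Hammett); in the chair the (E)-oxocarbenium has the aryl group and the C6 side chain equatorial and trifluoroacetate adds equatorially to the ring cation, which sets C2 (R) and C4 (R) cis to the untouched C6 (S) centre, while the expelled oxygen simply becomes the free (1R) carbinol, so the two hydroxyls of 5 never have to be told apart; K2CO3/MeOH then cleaves the trifluoroacetate, the aryl acetate and the phenolic silyl ether in the same pot; closest known reaction type: the CF3CO2H-mediated Prins cyclisation of homoallylic alcohols with aldehydes and the acetal-opening Prins cyclisation of 4-allyl-1,3-dioxanes.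

**Compound list**
1 | (±)-hexa-1,5-dien-3-ol | C=CCC(O)C=C | starting material
2 | (1S)-1-[(2R)-oxiran-2-yl]but-3-en-1-ol | C=CC[C@H](O)[C@H]1CO1 | intermediate
3 | (4-bromophenoxy)(tert-butyl)dimethylsilane | CC(C)(C)[Si](C)(C)Oc1ccc(Br)cc1 | starting material
4 | {4-[(tert-butyldimethylsilyl)oxy]phenyl}magnesium bromide | CC(C)(C)[Si](C)(C)Oc1ccc([Mg]Br)cc1 | intermediate
5 | (2R,3S)-1-{4-[(tert-butyldimethylsilyl)oxy]phenyl}hex-5-ene-2,3-diol | C=CC[C@H](O)[C@H](O)Cc1ccc(O[Si](C)(C)C(C)(C)C)cc1 | intermediate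
6 | 4-formyl-2-methoxyphenyl acetate | COc1cc(C=O)ccc1OC(C)=O | starting material
7 | 4-[(4S,5R)-4-allyl-5-{4-[(tert-butyldimethylsilyl)oxy]benzyl}-1,3-dioxolan-2-yl]-2-methoxyphenyl acetate (acetal carbon: both epimers) | C=CC[C@@H]1OC(c2ccc(OC(C)=O)c(OC)c2)O[C@@H]1Cc3ccc(O[Si](C)(C)C(C)(C)C)cc3 | intermediate
8 | (E)-[(4-acetoxy-3-methoxyphenyl)methylidene][(2R,3S)-1-{4-[(tert-butyldimethylsilyl)oxy]phenyl}-2-hydroxyhex-5-en-3-yl]oxonium trifluoroacetate | C=CC[C@H](/[O+]=C/c1ccc(OC(C)=O)c(OC)c1)[C@H](O)Cc1ccc(O[Si](C)(C)C(C)(C)C)cc1.[O-]C(=O)C(F)(F)F | intermediate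
9 | (2R,4R,6S)-2-(4-acetoxy-3-methoxyphenyl)-6-[(1R)-2-{4-[(tert-butyldimethylsilyl)oxy]phenyl}-1-hydroxyethyl]oxan-4-yl trifluoroacetate | COc1cc([C@H]2C[C@@H](OC(=O)C(F)(F)F)C[C@@H]([C@H](O)Cc3ccc(O[Si](C)(C)C(C)(C)C)cc3)O2)ccc1OC(C)=O | intermediate
10 | (2R,4R,6S)-2-(4-hydroxy-3-methoxyphenyl)-6-[(1R)-1-hydroxy-2-(4-hydroxyphenyl)ethyl]oxan-4-ol | COc1cc([C@H]2C[C@@H](O)C[C@@H]([C@H](O)Cc3ccc(O)cc3)O2)ccc1O | target

**Total step count:** 5
**Longest linear sequence:** 4 steps (steps 1, 3, 4, 5; the branch through step 2 is equally long).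

**Steps most likely to fail**

Step 5 (the new ring-opening Prins cyclisation). It can fail if 7 only equilibrates or hydrolyses back to 5 and 6, if the regioisomeric oxocarbenium ion is trapped by the arene, or if capture at C4 is not clean. The fallback uses known chemistry only, sets out from epoxy alcohol 2 and comes back at target 10. The acetal route is given up and the two hydroxyls are told apart by protecting groups, so that the ordinary bimolecular Prins cyclisation of a mono-protected homoallylic alcohol with an aldehyde is enough.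
- 2 is silylated (Et3SiCl, imidazole, DMF, 0 °C) to triethyl{[(1S)-1-[(2R)-oxiran-2-yl]but-3-en-1-yl]oxy}silane F1.
- F1 is opened by 4 (1.5 equiv, CuI 10 mol %, THF, −30 °C) to (2R,3S)-1-{4-[(tert-butyldimethylsilyl)oxy]phenyl}-3-[(triethylsilyl)oxy]hex-5-en-2-ol F2.
- BzCl, pyridine and DMAP give (2R,3S)-1-{4-[(tert-butyldimethylsilyl)oxy]phenyl}-3-[(triethylsilyl)oxy]hex-5-en-2-yl benzoate F3.
- PPTS in MeOH removes only the triethylsilyl group and gives (2R,3S)-1-{4-[(tert-butyldimethylsilyl)oxy]phenyl}-3-hydroxyhex-5-en-2-yl benzoate F4.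
- F4 and aldehyde 6 in CF3CO2H/CH2Cl2 (0 °C → rt) give, through the usual chair transition state, (2R,4R,6S)-2-(4-acetoxy-3-methoxyphenyl)-6-[(1R)-1-(benzoyloxy)-2-{4-[(tert-butyldimethylsilyl)oxy]phenyl}ethyl]oxan-4-yl trifluoroacetate F5, which is not isolated.
- K2CO3 in MeOH removes trifluoroacetate, benzoate, acetate and the phenolic silyl group and delivers 10.

Step 1 (Sharpless kinetic resolution). A monosubstituted alkene is epoxidised slowly, the small epoxy alcohol is volatile and water-soluble, the yield is capped below 50 %, and the ee depends on stopping at the right conversion. The fallback sets out from Grignard reagent 4 and comes back at diol 5; both carbinol centres are taken from the chiral pool, so neither 1 nor the resolution is needed.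
- 2-Deoxy-D-ribose F6 is methylenated (Ph3P=CH2 from Ph3PCH3Br and KOtBu, 3.5 equiv, THF, 0 °C → rt) to (2R,3S)-hex-5-ene-1,2,3-triol F7, which already has both stereocentres of 5.
- Selective sulfonylation of the primary hydroxyl (TsCl, Bu2SnO 2 mol %, Et3N, CH2Cl2, 0 °C) gives (2R,3S)-2,3-dihydroxyhex-5-en-1-yl 4-methylbenzenesulfonate F8.
- F8 is added to 4 (3.5 equiv) and CuI (10 mol %) in THF at −20 °C → rt. After deprotonation the 2-alkoxide closes onto C1 to give the magnesium alkoxide of 2 in the flask, and the arylcopper species opens it at C1 as in step 3. Direct displacement of the tosylate leads to the same product, 5.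

Step 3 (Cu-catalysed epoxide opening with a free hydroxyl). The magnesium alkoxide next to the epoxide can undergo Payne rearrangement, MgBr2 can give a bromohydrin, and three equivalents of 4 are needed. The fallback sets out from epoxy alcohol 2 (with bromide 3) and comes back at diol 5; it avoids both the free alkoxide and the copper catalyst.
- 2 is protected (t-BuMe2SiCl, imidazole, DMF) as tert-butyldimethyl{[(1S)-1-[(2R)-oxiran-2-yl]but-3-en-1-yl]oxy}silane F9.
- Bromide 3 is converted by Br/Li exchange (n-BuLi, THF, −78 °C) into {4-[(tert-butyldimethylsilyl)oxy]phenyl}lithium F10, made in the flask.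
- F10 with BF3·OEt2 at −78 °C opens F9 at the terminal carbon to give (2R,3S)-3-[(tert-butyldimethylsilyl)oxy]-1-{4-[(tert-butyldimethylsilyl)oxy]phenyl}hex-5-en-2-ol F11.
- Camphorsulfonic acid (0.3 equiv) in MeOH at rt removes the alkyl silyl ether and leaves the phenolic one, giving 5.

**Further compounds**
F1 | step 5 | triethyl{[(1S)-1-[(2R)-oxiran-2-yl]but-3-en-1-yl]oxy}silane | C=CC[C@H](O[Si](CC)(CC)CC)[C@H]1CO1
F2 | step 5 | (2R,3S)-1-{4-[(tert-butyldimethylsilyl)oxy]phenyl}-3-[(triethylsilyl)oxy]hex-5-en-2-ol | C=CC[C@H](O[Si](CC)(CC)CC)[C@H](O)Cc1ccc(O[Si](C)(C)C(C)(C)C)cc1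
F3 | step 5 | (2R,3S)-1-{4-[(tert-butyldimethylsilyl)oxy]phenyl}-3-[(triethylsilyl)oxy]hex-5-en-2-yl benzoate | C=CC[C@H](O[Si](CC)(CC)CC)[C@H](OC(=O)c1ccccc1)Cc1ccc(O[Si](C)(C)C(C)(C)C)cc1
F4 | step 5 | (2R,3S)-1-{4-[(tert-butyldimethylsilyl)oxy]phenyl}-3-hydroxyhex-5-en-2-yl benzoate | C=CC[C@H](O)[C@H](OC(=O)c1ccccc1)Cc1ccc(O[Si](C)(C)C(C)(C)C)cc1
F5 | step 5 | (2R,4R,6S)-2-(4-acetoxy-3-methoxyphenyl)-6-[(1R)-1-(benzoyloxy)-2-{4-[(tert-butyldimethylsilyl)oxy]phenyl}ethyl]oxan-4-yl trifluoroacetate | COc1cc([C@H]2C[C@@H](OC(=O)C(F)(F)F)C[C@@H]([C@H](OC(=O)c4ccccc4)Cc3ccc(O[Si](C)(C)C(C)(C)C)cc3)O2)ccc1OC(C)=O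
F6 | step 1 | 2-deoxy-D-ribose ((3S,4R)-3,4,5-trihydroxypentanal, drawn open-chain) | O=CC[C@H](O)[C@H](O)CO
F7 | step 1 | (2R,3S)-hex-5-ene-1,2,3-triol | C=CC[C@H](O)[C@H](O)CO
F8 | step 1 | (2R,3S)-2,3-dihydroxyhex-5-en-1-yl 4-methylbenzenesulfonate | C=CC[C@H](O)[C@H](O)COS(=O)(=O)c1ccc(C)cc1
F9 | step 3 | tert-butyldimethyl{[(1S)-1-[(2R)-oxiran-2-yl]but-3-en-1-yl]oxy}silane | C=CC[C@H](O[Si](C)(C)C(C)(C)C)[C@H]1CO1
F10 | step 3 | {4-[(tert-butyldimethylsilyl)oxy]phenyl}lithium | [Li]c1ccc(O[Si](C)(C)C(C)(C)C)cc1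
F11 | step 3 | (2R,3S)-3-[(tert-butyldimethylsilyl)oxy]-1-{4-[(tert-butyldimethylsilyl)oxy]phenyl}hex-5-en-2-ol | C=CC[C@H](O[Si](C)(C)C(C)(C)C)[C@H](O)Cc1ccc(O[Si](C)(C)C(C)(C)C)cc1
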